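The cyclohexene is disconnected at C1–C2, the bond between the ring stereocentre and the methyl-bearing olefinic carbon. An allylsilane-terminated asymmetric intramolecular Heck reaction of an acyclic (Z)-2-iodoalkene closes the ring 6-exo, sets C1 under ligand control, places the C2=C3 alkene from the vinyl iodide and ejects silicon to leave a vinyl group on C1. The step exploits that C1 is a tertiary allylic carbon next to the quaternary C6 and bears a two-carbon arm. Hydroboration of that vinyl group and B-alkyl Suzuki coupling with an (E)-iodobutenyl tetramethoxybenzene then complete the side chain; oxidative demethylation and selective hydrolysis unveil the hydroxy-methoxyquinone.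

Key step: step 5

Assumption: the sense of induction of the Heck cyclization is assigned by analogy with silane-terminated Heck cyclizations; (R)-BINAP is written for the (S)-product, and the antipodal ligand would be used if a pilot run showed the opposite sense.

Step 1
Reactants: 1 2,2-dimethylpent-4-enal
Product: 2 trimethyl[(2Z)-4,4-dimethylhepta-2,6-dien-1-yl]silane
Conditions: Ph3PCH3Br, n-BuLi, THF, 0 °C; Me3SiCH2I, rt; n-BuLi, −78 °C; then 1, −78 °C to rt
Reagents that add atoms: methyltriphenylphosphonium bromide, C[P+](c1ccccc1)(c1ccccc1)c1ccccc1.[Br-]; (iodomethyl)trimethylsilane, C[Si](C)(C)CI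
Why: Wittig olefination with the β-silyl ylide made in the flask by alkylating Ph3P=CH2 with Me3SiCH2I (Seyferth–Fleming allylsilane synthesis); the non-stabilised ylide and the non-enolisable α-quaternary aldehyde should favour the (Z)-alkene, and no stereocentre is formed.

Step 2
Reactants: 2 trimethyl[(2Z)-4,4-dimethylhepta-2,6-dien-1-yl]silane
Product: 4 (5Z)-4,4-dimethyl-7-(trimethylsilyl)hept-5-en-1-ol, via B-alkyl-9-BBN adduct 3 (not isolated)
Conditions: 9-BBN, THF, 0 °C to rt; then 3 M NaOH, 30% H2O2, 0 °C to rt
Reagents that add atoms: hydrogen peroxide, OO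
Why: Hydroboration–oxidation, in which 9-BBN adds to the monosubstituted terminal alkene far faster than to the hindered 1,2-disubstituted allylsilane alkene and puts boron on the terminal carbon, and alkaline peroxide turns C–B into C–OH without cleaving the allyl–silicon bond.

Step 3
Reactants: 4 (5Z)-4,4-dimethyl-7-(trimethylsilyl)hept-5-en-1-ol
Product: 5 (5Z)-4,4-dimethyl-7-(trimethylsilyl)hept-5-enal
Conditions: Dess–Martin periodinane, NaHCO3, CH2Cl2, 0 °C to rt
Reagents that add atoms: none
Why: Dess–Martin oxidation under bicarbonate buffer stops at the aldehyde and is mild enough for the acid-sensitive allylsilane.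

Step 4
Reactants: 5 (5Z)-4,4-dimethyl-7-(trimethylsilyl)hept-5-enal
Product: 6 trimethyl[(2Z,7Z)-8-iodo-4,4-dimethylnona-2,7-dien-1-yl]silane
Conditions: Ph3PEtI, n-BuLi, THF, rt; I2, −78 °C; NaHMDS, −20 °C; then 5, −78 to −20 °C
Reagents that add atoms: ethyltriphenylphosphonium iodide, CC[P+](c1ccccc1)(c1ccccc1)c1ccccc1.[I-]; iodine, II
Why: Stork–Zhao-type Wittig olefination with the α-iodo ylide Ph3P=C(I)CH3, a non-stabilised ylide that should give the (Z)-2-iodoalk-2-ene (iodine cis to the chain) under kinetic control, the geometry that later places the alkene inside the ring.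

Step 5
Reactants: 6 trimethyl[(2Z,7Z)-8-iodo-4,4-dimethylnona-2,7-dien-1-yl]silane
Product: 7 (6S)-6-ethenyl-1,5,5-trimethylcyclohex-1-ene
Conditions: Pd2(dba)3·CHCl3 (2.5 mol %), (R)-BINAP (7 mol %), Ag3PO4 (1.1 equiv), DMF, 80 °C
Reagents that add atoms: none
Why: Oxidative addition of the (Z)-vinyl iodide to zerovalent palladium with retention, iodide abstraction by Ag3PO4 to a cationic vinylpalladium–BINAP complex, syn-carbopalladation of the allylsilane alkene (new bond C3–C8 of 6, which is C1–C2 of the cyclohexene of the target, with palladium on the carbon β to silicon) and anti-elimination of palladium and the silyl group, which releases the vinyl group and zerovalent palladium. The closest known reaction is the allylsilane-terminated asymmetric intramolecular Heck reaction, which forms six-membered rings carrying a tertiary vinyl-substituted stereocentre. The ring closes in the 6-exo-trig mode. The new stereocentre is set in the migratory insertion, where the C2-symmetric bisphosphine on cationic palladium differentiates the two faces of the (Z)-alkene. The step needs 6-exo over 7-endo insertion, secured by the three-atom tether, the gem-dimethyl group and the preference of palladium for the carbon β to silicon, and it needs desilylative termination instead of β-hydride loss from the new stereocentre, secured by the β-silicon effect under halide-free silver conditions, so that the stereocentre is not erased and no palladium hydride can move the ring alkene. The (Z)-geometry of the iodide guarantees that the trisubstituted alkene ends up endocyclic next to the stereocentre.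

Step 6
Reactants: 8 but-2-yn-1-ol
Product: 10 (2E)-3-iodobut-2-en-1-ol, via bis-zirconocene intermediate 9 (not isolated)
Conditions: Cp2Zr(H)Cl (2.2 equiv), THF, rt; then I2, 0 °C; aqueous work-up
Reagents that add atoms: iodine, II
Why: Hydrozirconation–iodination, in which the first equivalent of Cp2Zr(H)Cl turns the hydroxyl into a bulky zirconium alkoxide, the second adds Zr–H syn across the alkyne with zirconium on the less hindered methyl-bearing carbon (thermodynamic control with excess reagent), and iodinolysis with retention gives the (E)-3-iodoalkene.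

Step 7
Reactants: 10 (2E)-3-iodobut-2-en-1-ol
Product: 11 (2E)-1-bromo-3-iodobut-2-ene
Conditions: CBr4, PPh3, CH2Cl2, 0 °C
Reagents that add atoms: tetrabromomethane, BrC(Br)(Br)Br
Why: Appel bromination converts the primary allylic alcohol into the bromide under neutral conditions without touching the vinyl iodide or the alkene geometry.

Step 8
Reactants: 12 1,2,4,5-tetramethoxybenzene; 11 (2E)-1-bromo-3-iodobut-2-ene
Product: 15 3-[(2E)-3-iodobut-2-en-1-yl]-1,2,4,5-tetramethoxybenzene, via aryllithium 13 (not isolated), via arylcopper 14 (not isolated)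
Conditions: 12, n-BuLi, TMEDA, THF, 0 °C; CuBr·SMe2, −78 to −40 °C; then 11, −78 to 0 °C
Reagents that add atoms: none
Why: Directed ortho-lithiation between two methoxy groups, transmetalation to the arylcopper and SN2 allylation at the primary allylic bromide, in which the soft arylcopper should not undergo iodine–metal exchange with the vinyl iodide at low temperature and the hindered iodine-bearing γ-carbon disfavours SN2′ attack.

Step 9
Reactants: 7 (6S)-6-ethenyl-1,5,5-trimethylcyclohex-1-ene; 15 3-[(2E)-3-iodobut-2-en-1-yl]-1,2,4,5-tetramethoxybenzene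
Product: 17 1,2,4,5-tetramethoxy-3-{(2E)-3-methyl-5-[(1S)-2,6,6-trimethylcyclohex-2-en-1-yl]pent-2-en-1-yl}benzene, via B-alkyl-9-BBN adduct 16 (not isolated)
Conditions: 7, 9-BBN, THF, rt; then 15, PdCl2(dppf) (5 mol %), AsPh3, Cs2CO3, DMF–H2O, rt
Reagents that add atoms: none
Why: Chemoselective hydroboration of the monosubstituted vinyl group (boron on the terminal carbon, the trisubstituted ring alkene being inert to 9-BBN at rt) followed by B-alkyl Suzuki–Miyaura coupling, which proceeds with retention of the (E)-geometry of the vinyl iodide and does not involve the stereocentre.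

Step 10
Reactants: 17 1,2,4,5-tetramethoxy-3-{(2E)-3-methyl-5-[(1S)-2,6,6-trimethylcyclohex-2-en-1-yl]pent-2-en-1-yl}benzene
Product: 18 2,5-dimethoxy-3-{(2E)-3-methyl-5-[(1S)-2,6,6-trimethylcyclohex-2-en-1-yl]pent-2-en-1-yl}cyclohexa-2,5-diene-1,4-dione
Conditions: (NH4)2Ce(NO3)6, MeCN–H2O, 0 °C
Reagents that add atoms: water, O
Why: Oxidative demethylation of a para-dimethoxy pair by tetravalent cerium gives the 2,5-dimethoxy-1,4-benzoquinone (either para pair gives the same quinone by the symmetry of the arene), and the isolated trisubstituted alkenes should be oxidised much more slowly than the tetraalkoxyarene.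

Step 11
Reactants: 18 2,5-dimethoxy-3-{(2E)-3-methyl-5-[(1S)-2,6,6-trimethylcyclohex-2-en-1-yl]pent-2-en-1-yl}cyclohexa-2,5-diene-1,4-dione
Product: 20 2-hydroxy-5-methoxy-3-{(2E)-3-methyl-5-[(1S)-2,6,6-trimethylcyclohex-2-en-1-yl]pent-2-en-1-yl}cyclohexa-2,5-diene-1,4-dione, via potassium quinonolate 19 (not isolated)
Conditions: KOH, MeOH–H2O, rt; then 1 M HCl
Reagents that add atoms: potassium hydroxide, [K+].[OH-]
Why: Addition–elimination (vinylogous ester saponification) by hydroxide at the methoxy-bearing carbon next to the side chain, whose methoxy group is twisted out of conjugation by its two flanking substituents and should therefore be the more electrophilic, while the hydroxyquinone anion formed resists a second substitution and base leaves the alkenes untouched.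

Compound list
1 | 2,2-dimethylpent-4-enal | O=CC(C)(C)CC=C | starting material
2 | trimethyl[(2Z)-4,4-dimethylhepta-2,6-dien-1-yl]silane | C[Si](C)(C)C/C=C\C(C)(C)CC=C | intermediate
3 | 9-[(5Z)-4,4-dimethyl-7-(trimethylsilyl)hept-5-en-1-yl]-9-borabicyclo[3.3.1]nonane | C[Si](C)(C)C/C=C\C(C)(C)CCCB1C2CCCC1CCC2 | intermediate
4 | (5Z)-4,4-dimethyl-7-(trimethylsilyl)hept-5-en-1-ol | C[Si](C)(C)C/C=C\C(C)(C)CCCO | intermediate
5 | (5Z)-4,4-dimethyl-7-(trimethylsilyl)hept-5-enal | C[Si](C)(C)C/C=C\C(C)(C)CCC=O | intermediate
6 | trimethyl[(2Z,7Z)-8-iodo-4,4-dimethylnona-2,7-dien-1-yl]silane | C[Si](C)(C)C/C=C\C(C)(C)CC/C=C(/C)I | intermediate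
7 | (6S)-6-ethenyl-1,5,5-trimethylcyclohex-1-ene | C=C[C@@H]1C(C)=CCCC1(C)C | intermediate
8 | but-2-yn-1-ol | CC#CCO | starting material
9 | chloro{(2E)-4-[(chlorozirconocenyl)oxy]but-2-en-2-yl}zirconocene | C/C(=C\CO[Zr](Cl)(C1C=CC=C1)C1C=CC=C1)[Zr](Cl)(C1C=CC=C1)C1C=CC=C1 | intermediate
10 | (2E)-3-iodobut-2-en-1-ol | OC/C=C(\C)I | intermediate
11 | (2E)-1-bromo-3-iodobut-2-ene | BrC/C=C(\C)I | intermediate
12 | 1,2,4,5-tetramethoxybenzene | COc1cc(OC)c(OC)cc1OC | starting material
13 | (2,3,5,6-tetramethoxyphenyl)lithium | [Li]c1c(OC)c(OC)cc(OC)c1OC | intermediate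
14 | (2,3,5,6-tetramethoxyphenyl)copper | [Cu]c1c(OC)c(OC)cc(OC)c1OC | intermediate
15 | 3-[(2E)-3-iodobut-2-en-1-yl]-1,2,4,5-tetramethoxybenzene | COc1cc(OC)c(OC)c(C/C=C(\C)I)c1OC | intermediate
16 | 9-{2-[(1S)-2,6,6-trimethylcyclohex-2-en-1-yl]ethyl}-9-borabicyclo[3.3.1]nonane | C(CB1C2CCCC1CCC2)[C@@H]3C(C)=CCCC3(C)C | intermediate
17 | 1,2,4,5-tetramethoxy-3-{(2E)-3-methyl-5-[(1S)-2,6,6-trimethylcyclohex-2-en-1-yl]pent-2-en-1-yl}benzene | COc1cc(OC)c(OC)c(C/C=C(\C)CC[C@@H]2C(C)=CCCC2(C)C)c1OC | intermediate
18 | 2,5-dimethoxy-3-{(2E)-3-methyl-5-[(1S)-2,6,6-trimethylcyclohex-2-en-1-yl]pent-2-en-1-yl}cyclohexa-2,5-diene-1,4-dione | COC1=CC(=O)C(OC)=C(C/C=C(\C)CC[C@@H]2C(C)=CCCC2(C)C)C1=O | intermediate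
19 | potassium 4-methoxy-3,6-dioxo-2-{(2E)-3-methyl-5-[(1S)-2,6,6-trimethylcyclohex-2-en-1-yl]pent-2-en-1-yl}cyclohexa-1,4-dien-1-olate | COC1=CC(=O)C([O-])=C(C/C=C(\C)CC[C@@H]2C(C)=CCCC2(C)C)C1=O.[K+] | intermediate
20 | 2-hydroxy-5-methoxy-3-{(2E)-3-methyl-5-[(1S)-2,6,6-trimethylcyclohex-2-en-1-yl]pent-2-en-1-yl}cyclohexa-2,5-diene-1,4-dione | COC1=CC(=O)C(O)=C(C/C=C(\C)CC[C@@H]2C(C)=CCCC2(C)C)C1=O | target

Total step count: 11. Longest linear sequence: 8 steps (steps 1 to 5, then 9 to 11); steps 6 to 8 build the second fragment.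

Steps most likely to fail

Step 5. The migratory insertion may discriminate the alkene faces poorly, because the attacked carbon sits next to the quaternary centre, and β-hydride loss toward the new stereocentre may compete with desilylation. The fallback gives up ligand control and sets out from 6. Cyclization of 6 with an achiral ligand (Pd2(dba)3·CHCl3, dppf, Ag3PO4, DMF) should give racemic 6-ethenyl-1,5,5-trimethylcyclohex-1-ene F1. Hydroboration with 9-BBN gives the racemic B-alkyl-9-BBN adduct F2, and coupling with 15 as in step 9 gives the racemic tetramethoxyarene F3. The enantiomers of F3 are separated by preparative chromatography on a chiral stationary phase, and the route is re-entered at 17.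

Step 6. The hydrozirconation may place zirconium on the wrong alkyne carbon (directing by the alkoxide or incomplete equilibration), which would give the 2-iodo regioisomer. The fallback sets out from borane 16 and arylcopper 14 and returns at 17. Borane 16 is coupled under the conditions of step 9 with ethyl (2E)-3-{[(trifluoromethyl)sulfonyl]oxy}but-2-enoate F4, made from ethyl acetoacetate with Tf2O and aqueous Me4NOH, conditions that should give the (E)-enol triflate. This gives ethyl (2E)-3-methyl-5-[(1S)-2,6,6-trimethylcyclohex-2-en-1-yl]pent-2-enoate F5. DIBAL-H reduction gives (2E)-3-methyl-5-[(1S)-2,6,6-trimethylcyclohex-2-en-1-yl]pent-2-en-1-ol F6, and CBr4/PPh3 gives the allylic bromide (6S)-6-[(3E)-5-bromo-3-methylpent-3-en-1-yl]-1,5,5-trimethylcyclohex-1-ene F7. Allylation of arylcopper 14 (made from 12 as in step 8) with this bromide gives 17.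

Step 11. Hydroxide may attack the less hindered methoxy-bearing carbon instead, which would give the regioisomeric hydroxy-methoxyquinone. The fallback sets out from 18 and returns at 20. Exhaustive hydrolysis (2 M NaOH, EtOH, 60 °C, then acid) gives 2,5-dihydroxy-3-{(2E)-3-methyl-5-[(1S)-2,6,6-trimethylcyclohex-2-en-1-yl]pent-2-en-1-yl}cyclohexa-2,5-diene-1,4-dione F8. Acid-catalysed methanolysis (MeOH, catalytic H2SO4, rt) should then methylate only the hydroxyl remote from the side chain, the less hindered vinylogous acid position, and give 20.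

Further compounds
F1 | step 5 | racemic 6-ethenyl-1,5,5-trimethylcyclohex-1-ene | C=CC1C(C)=CCCC1(C)C
F2 | step 5 | racemic 9-[2-(2,6,6-trimethylcyclohex-2-en-1-yl)ethyl]-9-borabicyclo[3.3.1]nonane | C(CB1C2CCCC1CCC2)C1C(C)=CCCC1(C)C
F3 | step 5 | racemic 1,2,4,5-tetramethoxy-3-[(2E)-3-methyl-5-(2,6,6-trimethylcyclohex-2-en-1-yl)pent-2-en-1-yl]benzene | COc1cc(OC)c(OC)c(C/C=C(\C)CCC2C(C)=CCCC2(C)C)c1OC
F4 | step 6 | ethyl (2E)-3-{[(trifluoromethyl)sulfonyl]oxy}but-2-enoate | CCOC(=O)/C=C(\C)OS(=O)(=O)C(F)(F)F
F5 | step 6 | ethyl (2E)-3-methyl-5-[(1S)-2,6,6-trimethylcyclohex-2-en-1-yl]pent-2-enoate | CCOC(=O)/C=C(\C)CC[C@@H]1C(C)=CCCC1(C)C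
F6 | step 6 | (2E)-3-methyl-5-[(1S)-2,6,6-trimethylcyclohex-2-en-1-yl]pent-2-en-1-ol | OC/C=C(\C)CC[C@@H]1C(C)=CCCC1(C)C
F7 | step 6 | (6S)-6-[(3E)-5-bromo-3-methylpent-3-en-1-yl]-1,5,5-trimethylcyclohex-1-ene | BrC/C=C(\C)CC[C@@H]1C(C)=CCCC1(C)C
F8 | step 11 | 2,5-dihydroxy-3-{(2E)-3-methyl-5-[(1S)-2,6,6-trimethylcyclohex-2-en-1-yl]pent-2-en-1-yl}cyclohexa-2,5-diene-1,4-dione | OC1=CC(=O)C(O)=C(C/C=C(\C)CC[C@@H]2C(C)=CCCC2(C)C)C1=O
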